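Late in both runs, the isomer of the product A is still climbing while the target stays low. The two runs look nearly the same, though their charges differ.

| flask | substrate | remark | time |
|---|---|---|---|
| Wednesday's | 0.10 M | the very flask that is asked about, followed so far |  |
| Thursday's | 0.067 M | run made earlier |  |
| flask | 0.10 M |  | 6.0 d |

| run | time / d | isomer of the product A / % | target / % |
|---|---|---|---|
| Wednesday's | 0.250 | 1.0 | 2.0 |
| Wednesday's | 0.333 | 1.1 | 2.1 |
| Wednesday's | 0.500 | 2.0 | 1.5 |
| Wednesday's | 0.833 | 3.0 | 2.0 |
| Wednesday's | 1.25 | 4.1 | 1.4 |
| Wednesday's | 2.08 | 7.0 | 1.3 |
| Wednesday's | 3.00 | 9.1 | 1.5 |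
| Thursday's | 0.333 | 1.7 | 2.1 |
| Thursday's | 0.625 | 2.8 | 1.6 |
| Thursday's | 1.04 | 3.5 | 1.6 |
| Thursday's | 1.25 | 4.7 | 1.5 |
| Thursday's | 1.67 | 5.2 | 1.7 |
| Thursday's | 2.08 | 6.6 | 1.4 |
| Thursday's | 2.50 | 7.7 | 2.2 |

(scatter of a reading: 0.3 percentage points)

- the numbers in the tables scatter with a standard deviation of 0.3 percentage points

1. ratio of isomer of the product A to target at 15 min
2. ratio of isomer of the product A to target at 6.0 h
3. ratio of isomer of the product A to target at 6.0 d
4. which of isomer of the product A and target there is more of at 6.0 d

I write a balance of the charge: it is the isomer plus a rest, and the isomer grows out of that rest. I define the leak as the fraction of the rest that turns into the isomer per day, an apparent first-order constant. Wednesday's run has 9.1% at 3.00 d, which gives a leak of 0.0318 /d. Thursday's run has 7.7% at 2.50 d, which gives 0.0321 /d, nearly the same. So Wednesday's run ends higher because it was followed longer, not because of its charge.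

The target readings of both runs scatter around 1.71%. I assume this is a constant share of the rest. I also assume that the rest falls exponentially with the leak. In this reckoning the ratio of isomer to target is the exponential of leak times time, less one, over that share. The charge does not enter this reckoning.

For 6.0 d I reckon 12.3, with the isomer ahead. For 6.0 h I reckon 0.468, and for 15 min 0.0194. The last stands before any reading, so it assumes the target is already level.

The forecast says 0.02, 0.5 and 12, with isomer of the product A ahead, and gives as its ground: “The percentage rate does not depend on concentration”.

The flask gives 0.0440, 0.565 and 10.2, with isomer of the product A ahead, at 15.8% against 1.54% of target.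

    substrate ⇌ dormant form (K = 2.60, k = 2.60 /h)
    substrate ⇌ target (K = 0.120, k = 0.270 /h)
    substrate ⇌ isomer of the product A (K = 4.50, k = 0.00880 /h)
    substrate ⇌ isomer of the product B (K = 2.80, k = 0.320 /h)

Read from the end of the asked flask, its leak is 0.0286 /d, lower than my 0.0318 /d. The neighbouring flask holds 0.060 M of substrate and the same time. My rule has no charge in it, so I reckon 12.3 again. The neighbouring flask gives 10.2, the value of the asked flask. The neighbouring flask ends with 15.8% of isomer of the product A and 13% of its charge as substrate.

All runs are calculated from invented constants; noise was put on by code.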